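The earlier runs and the new flask were generated by integration for an exercise, and the scatter is random.

Divide the rate of making target by the catalyst charged: while that figure holds as the charge changes, the rate follows the charge.

common to all: free catalyst 50 µM
- east: substrate 0.070 M; reagent 0.055 M; run made earlier
- south-west: substrate 0.11 M; reagent 0.055 M; run made earlier
- flask: substrate 0.050 M; reagent 0.0550 M

| run | time / h | target / % | substrate / % |
|---|---|---|---|
| east | 1.00 | 0.8 | 99.2 |
| east | 2.00 | 1.7 | 98.6 |
| east | 2.50 | 1.9 | 97.9 |
| east | 4.00 | 2.7 | 97.1 |
| east | 6.00 | 3.9 | 96.0 |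
| east | 10.0 | 6.6 | 93.5 |
| east | 15.0 | 9.9 | 90.4 |
| south-west | 0.833 | 0.5 | 99.5 |
| south-west | 2.00 | 1.4 | 98.8 |
| south-west | 4.00 | 1.8 | 98.4 |
| south-west | 6.00 | 2.7 | 97.0 |
| south-west | 8.00 | 3.9 | 96.2 |
| south-west | 12.0 | 5.5 | 95.0 |
| south-west | 15.0 | 6.9 | 93.8 |

(standard deviation of a reading: 0.3 percentage points)

- no earlier run changes the charge of free catalyst; that part of a forecast is a guess

* factor on the rate of making target when 5.0 % of the substrate are converted if free catalyst is charged twice over
* factor on the rate when 5.0 % of the substrate are converted if free catalyst is charged at 500 µM instead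

I began with the east run, where the average rate over 15.0 h was 4.62 × 10⁻⁴ M h⁻¹, so the rate of making target per catalyst charged, the turnover frequency, was 9.24 h⁻¹. With the main step alone, turnover would go in proportion to [substrate], which gave 6.60 h⁻¹ for the new flask.

The second addition came from dividing the south-west rate, 5.06 × 10⁻⁴ M h⁻¹ over the same time, by the east rate, so that time dropped out. The south-west run held 1.57 times the substrate but ran just 1.10 times as fast. As a reading, that is an order in substrate of 0.201, as if the catalyst waited in a substrate-bound resting state. This order raised my figure for the new flask to 8.63 h⁻¹.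

The last addition was the catalyst itself, which no earlier run varied. If the turnover frequency held with the charge, the factors were 2 and 10.0, and those were my guess. The forecast stood lower, at 1.9 and 9, with the caution “Dimerisation or off-cycle aggregation would lower these factors”.

The new flask gave factors of 1.73 for the doubled charge and 5.26 for 500 µM.

    substrate + free catalyst → catalyst intermediate A (k = 2100 M⁻¹ h⁻¹)
    reagent + catalyst intermediate A ⇌ catalyst intermediate B (K = 57.0 M⁻¹, k = 340 M⁻¹ h⁻¹)
    catalyst intermediate B ⇌ free catalyst + target (K = 0.0640 M, k = 79.0 h⁻¹)
    2 catalyst intermediate A ⇌ resting dimer (K = 6800 M⁻¹, k = 38000 M⁻¹ h⁻¹)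

At 5.0 % conversion the new flask made target at 4.69 × 10⁻⁴ M h⁻¹, a turnover frequency of 9.38 h⁻¹ against my 8.63 h⁻¹. In the new flask at 6.00 h the resting dimer held 21.8 % of the catalyst charged, each dimer counted as two. At the same conversion, the turnover frequency of the new flask fell to 8.11 h⁻¹ with the doubled charge and to 4.93 h⁻¹ with 500 µM.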